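## Retrosynthetic overview
1. The caffeate aryl–vinyl bond is cut by a Heck disconnection to 4-iodocatechol and a C3 acrylate. The acrylate is carried through the route masked as its 3-chloropropanoate.
2. The 8α-OH and 7α-H come from radical opening of a 7α,8α-epoxide with trivalent titanium. The epoxide is made from a C7=C8 alkene.
3. Ring A is formed last, in the key step. A samarium ketyl at C3 closes 6-exo-dig onto a C5 ethynyl group, forming C3–C4 and giving the 3β-OH and the 4(15)-methylene together.
4. The C1–C2 bond comes from a Felkin-controlled supersilyl Mukaiyama aldol of an acetaldehyde enol ether, which sets the 1β-oxygen.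
5. Ring B is formed first, by an enantioselective Diels–Alder reaction of 2-isopropylbutadiene with (E)-2-methylpent-2-en-4-ynal. This sets C5 and C10 trans.

Assumption: eudesmane numbering (C1–C15) is used for the decalins and for the carbons that become them, and the (S)-oxazaborolidinium ion is taken to give the (1R,6S) adduct by the usual formyl C–H···O model; if the sense is opposite, the mirror-image catalyst is used.

## Route

Step 1
Reactants: 1 3-methylbut-1-yne; 2 ethylene
Product: 3 2-(propan-2-yl)buta-1,3-diene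
Conditions: second-generation Grubbs catalyst RuCl2(=CHPh)(PCy3)(H2IMes) (3 mol%), ethylene (1 atm), CH2Cl2, rt; distil
Reagents that add atoms: none
Why: Ene–yne cross-metathesis with ethylene turns the terminal alkyne into the 2-substituted 1,3-diene with full atom economy, and no stereocenter is formed.

Step 2
Reactants: 4 ethynylmagnesium bromide; 5 (E)-3-(dimethylamino)-2-methylprop-2-enal
Product: 7 (E)-2-methylpent-2-en-4-ynal, via bromomagnesium alkoxide adduct 6 (not isolated)
Conditions: THF, 0 °C to rt; then 2 M aq HCl, 0 °C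
Reagents that add atoms: water, O
Why: 1,2-Addition of the alkynyl Grignard reagent to the vinylogous formamide, then acid-induced loss of water and hydrolysis of the vinylogous iminium ion (a formal vinylogous formylation), gives the enal, and the reversible iminium stage funnels the alkene to the more stable E isomer with the ethynyl group trans to CHO.

Step 3
Reactants: 3 2-(propan-2-yl)buta-1,3-diene; 7 (E)-2-methylpent-2-en-4-ynal
Product: 8 (1R,6S)-6-ethynyl-1-methyl-4-(propan-2-yl)cyclohex-3-ene-1-carbaldehyde (CHO and ethynyl trans)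
Conditions: (S)-3,3-diphenyl-1-(o-tolyl)oxazaborolidine from (S)-diphenylprolinol (20 mol%), Tf2NH (16 mol%), 3 (3 equiv), CH2Cl2, −78 to −40 °C
Reagents that add atoms: none
Why: In this catalytic enantioselective Diels–Alder reaction (Corey oxazaborolidinium ion) the formyl-bound catalyst shields one face of the enal and sets the absolute configuration, the 2-alkyl diene adds in the para sense (its nucleophilic C1 terminus to the β-carbon), and suprafacial addition to the E alkene places CHO and ethynyl trans, which fixes C10 (R) and C5 (S) with CH3-10 anti to H-5.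

Step 4
Reactants: 9 acetaldehyde
Product: 10 (ethenyloxy)tris(trimethylsilyl)silane (supersilyl vinyl ether)
Conditions: (Me3Si)3SiH, TfOH, CH2Cl2, 0 °C; then Et3N, 9, −78 °C to rt
Reagents that add atoms: tris(trimethylsilyl)silane, C[Si](C)(C)[SiH]([Si](C)(C)C)[Si](C)(C)C
Why: Protonolysis of the Si–H bond gives the silyl triflate, which O-silylates acetaldehyde under soft enolization with Et3N (silyl enol ether formation), and no stereocenter is formed.

Step 5
Reactants: 8 (1R,6S)-6-ethynyl-1-methyl-4-(propan-2-yl)cyclohex-3-ene-1-carbaldehyde; 10 (ethenyloxy)tris(trimethylsilyl)silane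
Product: 11 (3R)-3-[(1R,6S)-6-ethynyl-1-methyl-4-(propan-2-yl)cyclohex-3-en-1-yl]-3-{[tris(trimethylsilyl)silyl]oxy}propanal
Conditions: 10 (1.1 equiv), Tf2NH (0.1 mol%), CH2Cl2, −78 °C
Reagents that add atoms: none
Why: In this Mukaiyama cross-aldol of the supersilyl type the activated neopentyl aldehyde is attacked through an open Felkin–Anh transition state (C5 as the large group anti to the nucleophile, which passes over CH3-10), giving the 1R (1β) silyl ether, and the bulk of the transferred silyl group stops a second aldol on the product aldehyde.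

Step 6
Reactants: 11 (3R)-3-[(1R,6S)-6-ethynyl-1-methyl-4-(propan-2-yl)cyclohex-3-en-1-yl]-3-{[tris(trimethylsilyl)silyl]oxy}propanal
Product: 14 (1R,3S,5S,10R)-1-{[tris(trimethylsilyl)silyl]oxy}eudesma-4(15),7-dien-3-ol (trans-decalin; 1β-OSi; 3β-OH; H-5 α; CH3-10 β), via samarium ketyl radical 12 (not isolated), via C15 vinyl radical 13 (not isolated)
Conditions: SmI2 (3 equiv), HMPA (12 equiv), t-BuOH (2.5 equiv), THF (0.005 M), 0 °C, slow addition of 11
Reagents that add atoms: none
Why: In this ketyl–alkyne radical cyclization, divalent samarium in SmI2–HMPA reduces the aldehyde to a ketyl radical that adds 6-exo-dig to the inner alkyne carbon C4 through a chair with the bulky O–Sm and O–Si groups both equatorial (3S, 3β-OH), the σ-vinyl radical then takes a hydrogen atom from THF to leave the 4(15)-methylene group, and because the new bond lies away from C5 and C10 the trans ring fusion set in step 3 is carried over unchanged.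

Step 7
Reactants: 14 (1R,3S,5S,10R)-1-{[tris(trimethylsilyl)silyl]oxy}eudesma-4(15),7-dien-3-ol; 15 3-chloropropanoyl chloride
Product: 16 (1R,3S,5S,10R)-1-{[tris(trimethylsilyl)silyl]oxy}eudesma-4(15),7-dien-3-yl 3-chloropropanoate
Conditions: pyridine, CH2Cl2, 0 °C
Reagents that add atoms: none
Why: Acylation of the only free hydroxyl group with an acid chloride under pyridine (too weak a base for dehydrochlorination) installs a masked acrylate that is inert to the dioxirane and to carbon radicals, with retention at C3.

Step 8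
Reactants: 16 (1R,3S,5S,10R)-1-{[tris(trimethylsilyl)silyl]oxy}eudesma-4(15),7-dien-3-yl 3-chloropropanoate
Product: 17 (1R,3S,5S,10R)-1-hydroxyeudesma-4(15),7-dien-3-yl 3-chloropropanoate
Conditions: HF·pyridine, THF, 0 °C to rt
Reagents that add atoms: none
Why: Fluoride-driven Si–O cleavage removes the supersilyl group before any oxidant can attack its Si–Si bonds, and acyl migration from O3 to O1 is ruled out because the two equatorial oxygens of the rigid trans-decalin cannot reach each other.

Step 9
Reactants: 17 (1R,3S,5S,10R)-1-hydroxyeudesma-4(15),7-dien-3-yl 3-chloropropanoate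
Product: 18 7α,8α-epoxy-1β-hydroxyeudesm-4(15)-en-3β-yl 3-chloropropanoate
Conditions: DMDO (1.05 equiv), acetone/CH2Cl2, −40 to 0 °C
Reagents that add atoms: dimethyldioxirane, CC1(C)OO1
Why: Electrophilic dioxirane epoxidation picks the electron-rich trisubstituted C7=C8 alkene over the 1,1-disubstituted alkene that is deactivated by the allylic ester, and attack comes from the α face because the axial CH3-10 blocks the β face, which sets the C8–O bond α.

Step 10
Reactants: 18 7α,8α-epoxy-1β-hydroxyeudesm-4(15)-en-3β-yl 3-chloropropanoate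
Product: 20 (1R,3S,5S,7R,8S,10R)-1,8-dihydroxyeudesm-4(15)-en-3-yl 3-chloropropanoate, via C7 titanoxy radical 19 (not isolated)
Conditions: Cp2TiCl2 (2.5 equiv), Mn dust (8 equiv), H2O (20 equiv), THF, rt
Reagents that add atoms: none
Why: In this Nugent–RajanBabu reductive epoxide opening, Cp2TiCl (trivalent titanium) cleaves the C7–O bond homolytically to the more stable tertiary radical while oxygen stays α on C8, and the water complex of Cp2TiCl delivers a hydrogen atom along the axial α trajectory so that the isopropyl group ends equatorial (7R) next to the equatorial 8α-OH (8S).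

Step 11
Reactants: 21 catechol (benzene-1,2-diol)
Product: 22 4-iodobenzene-1,2-diol
Conditions: NIS (1.0 equiv), TFA (10 mol%), MeCN, 0 °C
Reagents that add atoms: N-iodosuccinimide, O=C1CCC(=O)N1I
Why: Electrophilic aromatic iodination under acid catalysis goes para to one hydroxyl group (position 4), the least hindered activated site, and the acidic medium disfavors oxidation to the quinone.

Step 12
Reactants: 20 (1R,3S,5S,7R,8S,10R)-1,8-dihydroxyeudesm-4(15)-en-3-yl 3-chloropropanoate; 22 4-iodobenzene-1,2-diol
Product: 24 (1R,3S,5S,7R,8S,10R)-1,8-dihydroxyeudesm-4(15)-en-3-yl (E)-3-(3,4-dihydroxyphenyl)prop-2-enoate (CNP0264533.1), via acrylate ester 23 (not isolated)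
Conditions: 22 (1.3 equiv), Pd(OAc)2 (5 mol%), Et3N (5 equiv), DMF, 70 °C, Ar
Reagents that add atoms: none
Why: Et3N first eliminates HCl from the β-chloro ester (E1cB) to unveil the acrylate, which then undergoes a ligand-free Mizoroki–Heck arylation at its terminal carbon (syn insertion, syn β-hydride elimination) to give the E cinnamate, while the equatorial C3–O bond lies in the nodal plane of the neighbouring alkene and so resists ionization by zerovalent palladium.

## Compound list
1 | 3-methylbut-1-yne | CC(C)C#C | starting material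
2 | ethylene | C=C | starting material
3 | 2-(propan-2-yl)buta-1,3-diene | C=CC(=C)C(C)C | intermediate
4 | ethynylmagnesium bromide | C#C[Mg]Br | starting material
5 | (E)-3-(dimethylamino)-2-methylprop-2-enal | CN(C)/C=C(\C)C=O | starting material
6 | bromomagnesium (E)-1-(dimethylamino)-2-methylpent-1-en-4-yn-3-olate (racemic carbinol carbon, lost in the next event) | CN(C)/C=C(\C)C(O[Mg]Br)C#C | intermediate
7 | (E)-2-methylpent-2-en-4-ynal | C#C/C=C(\C)C=O | intermediate
8 | (1R,6S)-6-ethynyl-1-methyl-4-(propan-2-yl)cyclohex-3-ene-1-carbaldehyde | O=C[C@]1(C)CC=C(C(C)C)C[C@H]1C#C | intermediate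
9 | acetaldehyde | CC=O | starting material
10 | (ethenyloxy)tris(trimethylsilyl)silane | C=CO[Si]([Si](C)(C)C)([Si](C)(C)C)[Si](C)(C)C | intermediate
11 | (3R)-3-[(1R,6S)-6-ethynyl-1-methyl-4-(propan-2-yl)cyclohex-3-en-1-yl]-3-{[tris(trimethylsilyl)silyl]oxy}propanal | O=CC[C@@H](O[Si]([Si](C)(C)C)([Si](C)(C)C)[Si](C)(C)C)[C@]1(C)CC=C(C(C)C)C[C@H]1C#C | intermediate
12 | samarium ketyl radical of 11 (radical on C3, O–SmI2) | I[Sm](I)O[CH]C[C@@H](O[Si]([Si](C)(C)C)([Si](C)(C)C)[Si](C)(C)C)[C@]1(C)CC=C(C(C)C)C[C@H]1C#C | intermediate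
13 | cyclized C15 vinyl radical (decalin, 3β-O–SmI2) | [CH]=C1[C@@H](O[Sm](I)I)C[C@@H](O[Si]([Si](C)(C)C)([Si](C)(C)C)[Si](C)(C)C)[C@]2(C)CC=C(C(C)C)C[C@@H]12 | intermediate
14 | (1R,3S,5S,10R)-1-{[tris(trimethylsilyl)silyl]oxy}eudesma-4(15),7-dien-3-ol | C=C1[C@@H](O)C[C@@H](O[Si]([Si](C)(C)C)([Si](C)(C)C)[Si](C)(C)C)[C@]2(C)CC=C(C(C)C)C[C@@H]12 | intermediate
15 | 3-chloropropanoyl chloride | O=C(Cl)CCCl | starting material
16 | (1R,3S,5S,10R)-1-{[tris(trimethylsilyl)silyl]oxy}eudesma-4(15),7-dien-3-yl 3-chloropropanoate | C=C1[C@@H](OC(=O)CCCl)C[C@@H](O[Si]([Si](C)(C)C)([Si](C)(C)C)[Si](C)(C)C)[C@]2(C)CC=C(C(C)C)C[C@@H]12 | intermediate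
17 | (1R,3S,5S,10R)-1-hydroxyeudesma-4(15),7-dien-3-yl 3-chloropropanoate | C=C1[C@@H](OC(=O)CCCl)C[C@@H](O)[C@]2(C)CC=C(C(C)C)C[C@@H]12 | intermediate
18 | 7α,8α-epoxy-1β-hydroxyeudesm-4(15)-en-3β-yl 3-chloropropanoate | C=C1[C@@H](OC(=O)CCCl)C[C@@H](O)[C@]2(C)C[C@H](O3)[C@@]3(C(C)C)C[C@@H]12 | intermediate
19 | C7 tertiary radical with 8α-O–TiCp2Cl | C=C1[C@@H](OC(=O)CCCl)C[C@@H](O)[C@]2(C)C[C@H]([O-])[C](C(C)C)C[C@@H]12.[Ti+4].[Cl-].c1cc[cH-]c1.c1cc[cH-]c1 | intermediate
20 | (1R,3S,5S,7R,8S,10R)-1,8-dihydroxyeudesm-4(15)-en-3-yl 3-chloropropanoate | C=C1[C@@H](OC(=O)CCCl)C[C@@H](O)[C@]2(C)C[C@H](O)[C@@H](C(C)C)C[C@@H]12 | intermediate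
21 | catechol | Oc1ccccc1O | starting material
22 | 4-iodobenzene-1,2-diol | Oc1ccc(I)cc1O | intermediate
23 | (1R,3S,5S,7R,8S,10R)-1,8-dihydroxyeudesm-4(15)-en-3-yl prop-2-enoate | C=C1[C@@H](OC(=O)C=C)C[C@@H](O)[C@]2(C)C[C@H](O)[C@@H](C(C)C)C[C@@H]12 | intermediate
24 | (2S,4R,4aR,6S,7R,8aS)-4,6-dihydroxy-4a-methyl-1-methylidene-7-(propan-2-yl)decahydronaphthalen-2-yl (E)-3-(3,4-dihydroxyphenyl)prop-2-enoate | C=C1[C@@H](OC(=O)/C=C/c2ccc(O)c(O)c2)C[C@@H](O)[C@]2(C)C[C@H](O)[C@@H](C(C)C)C[C@@H]12 | target

## Step count and risks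
Total step count: 12.
Longest linear sequence: 9 (steps 2, 3, 5, 6, 7, 8, 9, 10, 12).

**Step 6.** Addition of the ketyl to an unactivated terminal alkyne in the 6-exo-dig mode is slow. Simple reduction of the aldehyde, or pinacol coupling, may win. The fallback reverses the roles of the two partners; it sets out from 11 and comes back at 14.
- 11 is heated with Bu3SnH and AIBN in benzene at 80 °C with slow addition.
- The stannyl radical adds to C15. The C4 vinyl radical then closes 6-exo onto the aldehyde carbon, and the alkoxy radical is quenched by Bu3SnH.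
- This gives (E)-15-(tributylstannyl)-1β-{[tris(trimethylsilyl)silyl]oxy}eudesma-4(15),7-dien-3β-ol F1.
- Protodestannylation with HCl in Et2O/CH2Cl2 at −20 °C gives 14.

**Step 10.** Hydrogen-atom delivery to the C7 radical may be unselective. The radical may also disproportionate to an alkene. The fallback replaces kinetic control with thermodynamic control; it sets out from 18 and comes back at 20.
- BF3·OEt2 in CH2Cl2 at −78 °C triggers a Meinwald rearrangement: the C7–O bond ionizes and a hydride shifts 1,2 from C8.
- The acidic medium equilibrates C7 to the equatorial isopropyl epimer. This gives 1β-hydroxy-8-oxoeudesm-4(15)-en-3β-yl 3-chloropropanoate F2.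
- Single-electron reduction with SmI2–H2O in THF then gives the more stable equatorial 8α-alcohol 20.

**Step 12.** The unprotected catechol may be oxidized or may bind palladium. Zerovalent palladium may also ionize the allylic ester. The fallback forms the same alkene by metathesis; it sets out from 20 and 22 and comes back at 24.
- 20 is treated with Et3N alone (CH2Cl2, rt), and the acrylate 23 is isolated.
- 22 is vinylated with potassium vinyltrifluoroborate (PdCl2(dppf), Et3N, n-PrOH, 80 °C) to give 4-ethenylbenzene-1,2-diol F3.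
- Cross-metathesis of 23 with F3 uses the second-generation Hoveyda–Grubbs catalyst RuCl2(=CH-C6H4-2-OiPr)(H2IMes) in CH2Cl2 at 40 °C. It gives 24 as the E isomer.
- The hindered 1,1-disubstituted ring alkene does not take part.

## Further compounds
F1 | step 6 | (E)-15-(tributylstannyl)-1β-{[tris(trimethylsilyl)silyl]oxy}eudesma-4(15),7-dien-3β-ol | CCCC[Sn](CCCC)(CCCC)/C=C1/[C@@H](O)C[C@@H](O[Si]([Si](C)(C)C)([Si](C)(C)C)[Si](C)(C)C)[C@]2(C)CC=C(C(C)C)C[C@@H]12
F2 | step 10 | 1β-hydroxy-8-oxoeudesm-4(15)-en-3β-yl 3-chloropropanoate (7β-isopropyl) | C=C1[C@@H](OC(=O)CCCl)C[C@@H](O)[C@]2(C)CC(=O)[C@@H](C(C)C)C[C@@H]12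
F3 | step 12 | 4-ethenylbenzene-1,2-diol | C=Cc1ccc(O)c(O)c1
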